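**Plan**
- Retrosynthesis: the two O–CH2Ar bonds are cut first (PMB on the C2 ketal oxygen and on O6), then the C1′(farnesyl)–C2 bond, then the C2–O(PMB) bond. This leaves 6-hydroxybenzofuran-3(2H)-one and (2E,6E)-farnesol.
- Forward: the benzofuranone bicycle is bought intact. O6 is protected, C2 is raised to the hemiketal oxidation level (Br, then OPMB), the C15 chain is joined at C2, and both PMB groups are removed last.
- Enabling feature: C2 lies between ring oxygen O1 and the C3 ketone of the furanone ring, so its enolate is an aromatic 2-alkoxy-3-oxidobenzofuran, nucleophilic at C2. Farnesyl C1′ is the unsubstituted terminus of an allyl unit, the electrophilic end of a π-allyl–Pd complex.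
- Stereochemistry: the only stereocentre, C2 (R), is set in the C–C bond-forming step by the chiral Pd catalyst acting on the planar enolate. It is locked as the PMB ketal and unveiled under neutral conditions. The 2′E,6′E geometry comes with farnesol.

Key step: step 5

Assumption: the free 2-hydroxybenzofuran-3(2H)-one hemiketal is taken to be configurationally stable in neutral, non-basic media (base would open it to the achiral 1-aryl-1,2-dione), so C2 is kept as a PMB ketal until the buffered last step.
Assumption: the sense of induction of the ligand on this enolate cannot be fixed in advance; the ligand is used as the enantiomer that delivers R at C2.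

Step 1
Reactants: 1 6-hydroxybenzofuran-3(2H)-one
Product: 2 6-[(4-methoxybenzyl)oxy]benzofuran-3(2H)-one
Conditions: PMBCl (1.1 equiv), K2CO3, cat. Bu4NI, DMF, rt
Reagents that add atoms: 4-methoxybenzyl chloride, COc1ccc(CCl)cc1
Why: Williamson ether synthesis; the para-acyl phenol is far more acidic than the C2 methylene, so K2CO3 forms only the phenoxide, which is O-benzylated selectively.

Step 2
Reactants: 2 6-[(4-methoxybenzyl)oxy]benzofuran-3(2H)-one
Product: 4 rac-2-bromo-6-[(4-methoxybenzyl)oxy]benzofuran-3(2H)-one, via trimethylsilyl enol ether 3 (not isolated)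
Conditions: LiHMDS, TMSCl, THF, −78 °C; then NBS, −78 °C; cold neutral aqueous work-up, used crude
Reagents that add atoms: N-bromosuccinimide, O=C1CCC(=O)N1Br
Why: Regiospecific α-bromination of a ketone through its silyl enol ether; the aromatic 3-silyloxybenzofuran 3 should be brominated at C2 by NBS under cold, neutral conditions that spare the PMB ether and both arenes, and the new C2 centre is racemic and erased later.

Step 3
Reactants: 4 rac-2-bromo-6-[(4-methoxybenzyl)oxy]benzofuran-3(2H)-one
Product: 5 rac-2,6-bis[(4-methoxybenzyl)oxy]benzofuran-3(2H)-one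
Conditions: PMBOH (1.5 equiv), Ag2CO3, 4 Å MS, CH2Cl2, 0 °C → rt, dark
Reagents that add atoms: 4-methoxybenzyl alcohol, COc1ccc(CO)cc1
Why: Koenigs–Knorr-type silver-assisted substitution; C2–Br is both an α-halo ether and an α-halo ketone, so displacement by the alcohol should be fast, while insoluble Ag2CO3 takes up HBr without building up the enolate, giving a racemic mixed acetal.

Step 4
Reactants: 6 (2E,6E)-farnesol [(2E,6E)-3,7,11-trimethyldodeca-2,6,10-trien-1-ol]
Product: 7 tert-butyl (2E,6E)-3,7,11-trimethyldodeca-2,6,10-trien-1-yl carbonate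
Conditions: n-BuLi, THF, −78 °C; then Boc2O, −78 → 0 °C
Reagents that add atoms: di-tert-butyl dicarbonate, CC(C)(C)OC(=O)OC(=O)OC(C)(C)C
Why: O-acylation of the lithium alkoxide by Boc anhydride (carbonate formation); no bond at the allylic carbon is broken, so the primary position and the 2E,6E geometry are untouched.

Step 5
Reactants: 5 rac-2,6-bis[(4-methoxybenzyl)oxy]benzofuran-3(2H)-one; 7 tert-butyl (2E,6E)-farnesyl carbonate
Product: 8 (R)-2,6-bis[(4-methoxybenzyl)oxy]-2-[(2E,6E)-3,7,11-trimethyldodeca-2,6,10-trien-1-yl]benzofuran-3(2H)-one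
Conditions: Pd2(dba)3·CHCl3 (2.5 mol %), N,N′-(trans-cyclohexane-1,2-diyl)bis[2-(diphenylphosphino)benzamide] (DACH-phenyl Trost ligand, 7.5 mol %, whichever enantiomer leads to the 2R series), degassed toluene, 0 °C → rt
Reagents that add atoms: none
Why: Pd(0)–L* ionises the primary allylic carbonate 7 with loss of CO2 to a cationic η3-farnesyl–Pd complex and tert-butoxide, which removes the single C2–H of 5 (acidic because the conjugate base is the aromatic 2-alkoxy-3-oxidobenzofuran); the enolate then attacks the allyl ligand on the face opposite Pd to form the C1′–C2 bond. The closest known reaction type is the Trost asymmetric allylic alkylation (Tsuji–Trost reaction) of prochiral stabilised enolates, such as oxindoles, azlactones and α-oxygenated ketone enolates, with prenyl- and geranyl-type carbonates to give fully substituted centres. No ring is closed. The new C2 stereocentre is under catalyst control: the racemic centre of 5 is erased in the planar enolate and the chiral pocket of the diamide–bisphosphine ligand selects the enantiotopic enolate face, so the step is stereoconvergent. The step needs C- over O-allylation (the O-allyl enol ether is an aryl-type allyl ether that Pd(0) can re-ionise, whereas C-allylation is irreversible), attack at the unsubstituted terminus C1′ rather than the disubstituted C3′ (the fully substituted nucleophilic carbon would otherwise have to form two adjacent quaternary carbons), and retention of the 2′E geometry (syn/anti exchange needs an η1-Pd at the tertiary C3′ and should be slower than capture within the ion pair). The remote trisubstituted alkenes and both PMB ethers are inert to Pd(0).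

Step 6
Reactants: 8 (R)-2,6-bis[(4-methoxybenzyl)oxy]-2-[(2E,6E)-farnesyl]benzofuran-3(2H)-one
Product: 9 (R)-2,6-dihydroxy-2-[(2E,6E)-3,7,11-trimethyldodeca-2,6,10-trien-1-yl]benzofuran-3(2H)-one (target)
Conditions: DDQ (2.5 equiv), CH2Cl2/pH 7 phosphate buffer (10:1), 0 °C → rt; work-up at pH 6–7 (aq. sodium ascorbate), no basic wash
Reagents that add atoms: none
Why: Oxidative PMB cleavage with DDQ; hydride abstraction from each p-methoxybenzylic CH2 gives an oxocarbenium ion that water converts to p-anisaldehyde and the free OH, the C2–O bond is never broken and the medium stays neutral, so the (R) ketal should be carried over unchanged into the (R) hemiketal.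

**Compound list**
1 | 6-hydroxybenzofuran-3(2H)-one | O=C1COc2cc(O)ccc21 | starting material
2 | 6-[(4-methoxybenzyl)oxy]benzofuran-3(2H)-one | COc1ccc(COc2ccc3c(c2)OCC3=O)cc1 | intermediate
3 | 6-[(4-methoxybenzyl)oxy]-3-(trimethylsilyloxy)benzofuran | COc1ccc(COc2ccc3c(O[Si](C)(C)C)coc3c2)cc1 | intermediate (not isolated)
4 | rac-2-bromo-6-[(4-methoxybenzyl)oxy]benzofuran-3(2H)-one | COc1ccc(COc2ccc3c(c2)OC(Br)C3=O)cc1 | intermediate
5 | rac-2,6-bis[(4-methoxybenzyl)oxy]benzofuran-3(2H)-one | COc1ccc(COC2Oc3cc(OCc4ccc(OC)cc4)ccc3C2=O)cc1 | intermediate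
6 | (2E,6E)-farnesol | CC(C)=CCC/C(C)=C/CC/C(C)=C/CO | starting material
7 | tert-butyl (2E,6E)-3,7,11-trimethyldodeca-2,6,10-trien-1-yl carbonate | CC(C)=CCC/C(C)=C/CC/C(C)=C/COC(=O)OC(C)(C)C | intermediate
8 | (R)-2,6-bis[(4-methoxybenzyl)oxy]-2-[(2E,6E)-3,7,11-trimethyldodeca-2,6,10-trien-1-yl]benzofuran-3(2H)-one | CC(C)=CCC/C(C)=C/CC/C(C)=C/C[C@@]1(OCc2ccc(OC)cc2)Oc2cc(OCc3ccc(OC)cc3)ccc2C1=O | intermediate
9 | (R)-2,6-dihydroxy-2-[(2E,6E)-3,7,11-trimethyldodeca-2,6,10-trien-1-yl]benzofuran-3(2H)-one | CC(C)=CCC/C(C)=C/CC/C(C)=C/C[C@@]1(O)Oc2cc(O)ccc2C1=O | target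

**Step count**
Total steps: 6. Longest linear sequence: 5 (steps 1, 2, 3, 5, 6); step 4 is a one-step side branch.

**Steps most likely to fail**

1. Step 5. The risk is incomplete enantioface discrimination on a stabilised, weakly coordinating enolate, together with erosion of linear/E selectivity through the π-allyl intermediate or persistent O-allylation. The fallback sets out from 5 and 6 and comes back at 8. Farnesol 6 is converted with PBr3 (Et2O, 0 °C) to (2E,6E)-farnesyl bromide F1. Acetal 5 is then alkylated with it under chiral phase-transfer catalysis (O-allyl-N-(9-anthracenylmethyl)cinchonidinium bromide, solid CsOH·H2O, toluene/CH2Cl2, −40 °C). This is a direct SN2 displacement at the primary carbon, so it cannot transpose the allyl unit or isomerise the alkene, and the ion-paired chiral ammonium enolate controls the face. The pseudo-enantiomeric cinchoninium salt serves if the opposite sense is required.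

2. Step 3. The risk is decomposition of the labile α-bromo ketone (self-condensation through its enol, halogen transfer) competing with substitution, and self-etherification of the benzylic alcohol. The fallback is halide-free, sets out from 2 and comes back at 5. The potassium enolate of 2 (KHMDS, THF, −78 °C) is hydroxylated with 2-(phenylsulfonyl)-3-phenyloxaziridine to the cyclic hemiacetal rac-2-hydroxy-6-[(4-methoxybenzyl)oxy]benzofuran-3(2H)-one F2. Its hydroxyl is then etherified with 4-methoxybenzyl 2,2,2-trichloroacetimidate and catalytic La(OTf)3 (toluene, rt) to give 5.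

3. Step 6. The risk is slow cleavage of the aryl PMB ether, which forces long exposure to excess DDQ with oxidation at the allylic positions of the triene or of the freed phenol, and ring-opening of the hemiketal if the pH drifts. The fallback uses orthogonal protection, sets out from 1 and comes back at 9.
   - Phenol 1 is silylated (TIPSCl, imidazole, DMF) to 6-(triisopropylsilyloxy)benzofuran-3(2H)-one F3.
   - The conditions of step 2 give the trimethylsilyl enol ether 3-(trimethylsilyloxy)-6-(triisopropylsilyloxy)benzofuran F4, which is not isolated, and from it rac-2-bromo-6-(triisopropylsilyloxy)benzofuran-3(2H)-one F5.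
   - The conditions of step 3 give rac-2-[(4-methoxybenzyl)oxy]-6-(triisopropylsilyloxy)benzofuran-3(2H)-one F6.
   - The conditions of step 5 with 7 give (R)-2-[(4-methoxybenzyl)oxy]-2-[(2E,6E)-farnesyl]-6-(triisopropylsilyloxy)benzofuran-3(2H)-one F7.
   - TBAF buffered with AcOH (THF, 0 °C) removes the aryl silyl ether at the configurationally secure ketal stage to give (R)-6-hydroxy-2-[(4-methoxybenzyl)oxy]-2-[(2E,6E)-farnesyl]benzofuran-3(2H)-one F8.
   - One brief treatment with DDQ (1.1 equiv, CH2Cl2/pH 7 buffer, 0 °C) then cleaves only the more reactive alkyl-type PMB ketal and gives 9.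

**Further compounds**
F1 | step 5 | (2E,6E)-farnesyl bromide | CC(C)=CCC/C(C)=C/CC/C(C)=C/CBr
F2 | step 3 | rac-2-hydroxy-6-[(4-methoxybenzyl)oxy]benzofuran-3(2H)-one | COc1ccc(COc2ccc3c(c2)OC(O)C3=O)cc1
F3 | step 6 | 6-(triisopropylsilyloxy)benzofuran-3(2H)-one | O=C1COc2cc(O[Si](C(C)C)(C(C)C)C(C)C)ccc21
F4 | step 6 | 3-(trimethylsilyloxy)-6-(triisopropylsilyloxy)benzofuran | C[Si](C)(C)Oc1coc2cc(O[Si](C(C)C)(C(C)C)C(C)C)ccc12
F5 | step 6 | rac-2-bromo-6-(triisopropylsilyloxy)benzofuran-3(2H)-one | O=C1C(Br)Oc2cc(O[Si](C(C)C)(C(C)C)C(C)C)ccc21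
F6 | step 6 | rac-2-[(4-methoxybenzyl)oxy]-6-(triisopropylsilyloxy)benzofuran-3(2H)-one | COc1ccc(COC2Oc3cc(O[Si](C(C)C)(C(C)C)C(C)C)ccc3C2=O)cc1
F7 | step 6 | (R)-2-[(4-methoxybenzyl)oxy]-2-[(2E,6E)-3,7,11-trimethyldodeca-2,6,10-trien-1-yl]-6-(triisopropylsilyloxy)benzofuran-3(2H)-one | CC(C)=CCC/C(C)=C/CC/C(C)=C/C[C@@]1(OCc2ccc(OC)cc2)Oc2cc(O[Si](C(C)C)(C(C)C)C(C)C)ccc2C1=O
F8 | step 6 | (R)-6-hydroxy-2-[(4-methoxybenzyl)oxy]-2-[(2E,6E)-3,7,11-trimethyldodeca-2,6,10-trien-1-yl]benzofuran-3(2H)-one | CC(C)=CCC/C(C)=C/CC/C(C)=C/C[C@@]1(OCc2ccc(OC)cc2)Oc2cc(O)ccc2C1=O
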